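Readings and results are calculated from invented constants, and the scatter is random.

The product in the teal run stood at 25.1 % after 1.00 h, 33.0 % after 3.00 h and 33.6 % after 12.0 h. Its mean rate, as a share of the charge, fell from 0.251 h⁻¹ in the first hour to 0.0395 h⁻¹ over the next two, a factor of 6.35, and then to nothing within the scatter.

| flask | starting material | reagent | precatalyst | remark | time |
|---|---|---|---|---|---|
| green | 0.050 M (fed, over 4.0 min) | 0.028 M | 7.5 mM | run made earlier |  |
| grey | 0.050 M (fed, over 4.0 min) | 0.041 M | 7.5 mM | run made earlier |  |
| teal | 0.050 M (fed, over 4.0 min) | 0.087 M | 7.5 mM | run made earlier |  |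
| amber | 0.050 M (fed, over 4.0 min) | 0.075 M | 5.1 mM | run made earlier |  |
| spring | 0.015 M (fed, over 4.0 min) | 0.0250 M | 5.0 mM |  | 12 h |
| winter | 0.050 M (fed, over 4.0 min) | 0.0250 M | 5.0 mM |  | 12 h |
| summer | 0.050 M (fed, over 4.0 min) | 0.0750 M | 7.5 mM |  | 12 h |
| midnight | 0.012 M (fed, over 1.2 min) | 0.0750 M | 7.5 mM |  | 12 h |

| run | time / h | product / % |
|---|---|---|
| green | 2.50 | 13.4 |
| green | 5.00 | 12.5 |
| green | 8.00 | 13.1 |
| green | 10.0 | 12.1 |
| green | 12.0 | 13.0 |
| grey | 1.00 | 12.6 |
| grey | 2.00 | 17.4 |
| grey | 3.00 | 17.7 |
| grey | 6.00 | 18.1 |
| grey | 12.0 | 18.1 |
| teal | 1.00 | 25.1 |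
| teal | 3.00 | 33.0 |
| teal | 6.00 | 32.8 |
| teal | 8.00 | 32.8 |
| teal | 12.0 | 33.6 |
| amber | 2.50 | 29.1 |
| amber | 5.00 | 29.5 |
| amber | 8.00 | 29.4 |
| amber | 10.0 | 29.3 |
| amber | 12.0 | 29.6 |

(readings scatter by 0.3 percentage points)

- steps that have been proposed: starting material + reagent + catalyst <-> product + catalyst; precatalyst <-> catalyst

1. the flasks by amount of product, in percent of the starting material charged, highest first, at 12 h (spring / winter / summer / midnight)
2. the same order at 2.0 d (spring / winter / summer / midnight)
3. the amount of product, in percent of the starting material charged of the flask you put first, at 12 h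
4. the amount of product, in percent of the starting material charged of the flask you put last, at 12 h

On the proposed step one catalyst carries both directions, so I set the forward rate, proportional to [starting material][reagent], against the back rate, proportional to [product], and the catalyst cancels from their ratio. Net rate ends where they are equal, at [product]/([starting material][reagent]) = K. The amber plateau, with a mean of 29.4 %, read K = 6.90 L mol⁻¹. The teal plateau, with 7.5 mM of precatalyst against amber's 5.1 mM, read 7.00 L mol⁻¹. Teal was flat by 3.00 h and amber, on 5.1 mM of precatalyst, by 2.50 h, and 12 h is 4.00 times the later of these, so I expected the flasks to read alike at 12 h and 2.0 d.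

For midnight, K times [reagent] gives 0.517. I call this the pull: the forward rate over the back rate at equal amounts of starting material and product. With midnight's reagent at 6.25 times its starting material, the step was nearly pseudo-first-order, so I first replaced the reagent's curve by its starting value. With the catalyst set aside, since it cancels, the forward term then fell as starting material went, the back term climbed with product, and they met at pull/(1 + pull), or 34.1 %. There the forward term stood at 65.9 % of its starting value. But the spent reagent cut it by a further factor of 0.945, which lowered the pull to 0.489 and the end to 32.8 %. Winter and spring started at a pull of 0.172, smaller than midnight's by a factor of 3.01. Midnight was charged with less starting material than summer, and spring with less than winter, so I expected each of these to spend less of its reagent, and I ranked midnight, summer, spring, winter at both times.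

The forecast, judging that “this is true equilibrium, not catalyst death”, gave midnight > summer > spring > winter and midnight > summer > spring > winter, with 33.2 % on top and 11.8 % lowest, its top above my 32.8 %. The flasks gave midnight > summer > spring > winter at 12.0 h and midnight > summer > spring > winter at 2.0 d, with midnight at 32.9 % and winter at 11.7 % at 12.0 h.

    starting material + reagent + catalyst ⇌ product + catalyst, rate k1*[starting material]*[reagent]*[catalyst] forward; the back reaction follows from the equilibrium constant (K = 6.89 L mol⁻¹, k = 74.6 L² mol⁻² min⁻¹)
    precatalyst ⇌ catalyst (K = 0.883, k = 0.00710 min⁻¹)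

Midnight, with its lowered pull of 0.489, gave 32.9 % of product against my 32.8 %. A neighbour of midnight, charged with 0.19 M of reagent, took the same reckoning. Midnight's starting pull, scaled by the reagent, became 1.31, which ended at 56.7 % on the first pass. Spent reagent lowered the pull to 1.26, and the end to 55.8 %. That neighbour gave 55.8 % of product, with 44 % of its starting material left.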